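The lactone is opened retrosynthetically to an acyclic homophthalate, and everything rests on making its two ortho C–C bonds together: an aryne inserts into a C–C bond of dimethyl malonate, so that the adjacent benzene-ring carbons C8a and C4a receive the carboxyl carbon C1 and the methylene C4 in one operation. The feature exploited is the C8 oxygen next to C8a on the benzenoid ring, which directs the carbanion to C4a and the acyl group to C8a. The precursor is an ortho-trimethylsilyl aryl triflate bearing methoxy groups at the future C6 and C8. The C3 stereocentre is set later by asymmetric transfer hydrogenation of an ynone.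

Key step: step 4

Remark: the target SMILES is read as the (3R) enantiomer; locants follow isochroman-1-one numbering (C1 lactone carbonyl, O2, C3, C4, C4a, C5 to C8, C8a).

Step 1
Reactants: 1 3,5-dimethoxyphenol
Product: 2 2-bromo-3,5-dimethoxyphenol
Conditions: NBS (1.0 equiv), CH2Cl2, −78 °C to rt
Reagents that add atoms: N-bromosuccinimide, O=C1CCC(=O)N1Br
Why: Electrophilic aromatic bromination of the strongly activated phenol should take place at one of the two equivalent positions ortho to the hydroxyl and para to a methoxy group, which are favoured statistically and are less crowded than the position between the two methoxy groups, and any para-bromo isomer can be removed by chromatography.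

Step 2
Reactants: 2 2-bromo-3,5-dimethoxyphenol
Product: 3 (2-bromo-3,5-dimethoxyphenoxy)trimethylsilane
Conditions: HMDS, THF, 70 °C; concentrate and use crude
Reagents that add atoms: hexamethyldisilazane, C[Si](C)(C)N[Si](C)(C)C
Why: O-silylation of a phenol with hexamethyldisilazane is driven by loss of ammonia and leaves no salt, so the moisture-sensitive aryl silyl ether can be carried on without purification.

Step 3
Reactants: 3 (2-bromo-3,5-dimethoxyphenoxy)trimethylsilane
Product: 5 3,5-dimethoxy-2-(trimethylsilyl)phenyl trifluoromethanesulfonate, via lithium 3,5-dimethoxy-2-(trimethylsilyl)phenoxide 4 (not isolated)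
Conditions: n-BuLi, THF, −100 to −78 °C; then Tf2O, −100 °C to rt
Reagents that add atoms: trifluoromethanesulfonic anhydride, O=S(=O)(OS(=O)(=O)C(F)(F)F)C(F)(F)F
Why: Bromine–lithium exchange gives an aryllithium next to the silyloxy group, which undergoes the retro-Brook 1,3-shift of silicon from oxygen to carbon to give the more stable phenoxide, and this is O-sulfonylated in the same flask by Tf2O.

Step 4
Reactants: 5 3,5-dimethoxy-2-(trimethylsilyl)phenyl trifluoromethanesulfonate; 6 dimethyl malonate
Product: 9 methyl 2,4-dimethoxy-6-(2-methoxy-2-oxoethyl)benzoate, via 3,5-dimethoxybenzyne 7 (not isolated), via benzocyclobutenoxide 8 (not isolated)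
Conditions: KF, 18-crown-6, 6 (2 equiv), THF, 0 °C to rt
Reagents that add atoms: none
Why: Fluoride attacks silicon and the ortho triflate departs to give aryne 7, and the malonate anion adds to the aryne carbon away from the neighbouring methoxy group (future C4a), because the aryl anion then develops at the carbon beside the electron-withdrawing C–O bond (future C8a). That anion adds to one ester carbonyl of the malonate unit in a 4-exo-trig closure to give the strained alkoxide 8, which opens by cleavage of the original malonate C–C bond to the ester-stabilised benzylic anion, so that the carboxyl carbon ends on C8a and the methylene on C4a. The closest known reaction type is the fluoride-triggered insertion of arynes into the C–C sigma bond of malonates and beta-keto esters (aryne acyl-alkylation). The four-membered ring is transient, no ring remains in 9 and no stereocentre is created. The step needs regioselective addition to the unsymmetrical aryne, secured by the methoxy group next to the triple bond, and ring closure faster than protonation of the aryl anion, favoured by the aprotic medium. Excess malonate, more acidic than the product, should protonate the benzylic anion and suppress a second arylation.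

Step 5
Reactants: 9 methyl 2,4-dimethoxy-6-(2-methoxy-2-oxoethyl)benzoate
Product: 10 methyl 2,4-dimethoxy-6-{2-[methoxy(methyl)amino]-2-oxoethyl}benzoate
Conditions: MeNHOMe·HCl, AlMe3, CH2Cl2, 0 °C to rt; aq. HCl work-up
Reagents that add atoms: N,O-dimethylhydroxylamine hydrochloride, CNOC.Cl
Why: Weinreb amidation of an ester with the aluminium amide generated from AlMe3 and MeNHOMe·HCl should convert only the unhindered aliphatic ester, because the benzoate carbonyl is shielded by its two ortho substituents and deactivated by the methoxy donors.

Step 6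
Reactants: 11 undec-10-yn-1-ol
Product: 12 [(undec-10-yn-1-yloxy)methyl]benzene (benzyl undec-10-yn-1-yl ether)
Conditions: NaH (1.1 equiv), BnBr, n-Bu4NI (cat.), THF, 0 °C to rt
Reagents that add atoms: benzyl bromide, BrCc1ccccc1
Why: Williamson ether synthesis on the sodium alkoxide protects the primary alcohol as a benzyl ether, the far less acidic alkyne C–H remaining untouched when about one equivalent of NaH is used.

Step 7
Reactants: 10 methyl 2,4-dimethoxy-6-{2-[methoxy(methyl)amino]-2-oxoethyl}benzoate; 12 [(undec-10-yn-1-yloxy)methyl]benzene
Product: 14 methyl 2-[13-(benzyloxy)-2-oxotridec-3-yn-1-yl]-4,6-dimethoxybenzoate, via lithium acetylide 13 (not isolated)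
Conditions: 12, n-BuLi, THF, −78 °C; then 10, −78 to −40 °C; AcOH quench at −78 °C
Reagents that add atoms: none
Why: Acylation of the lithium acetylide by the Weinreb amide stops at the chelated tetrahedral adduct, which collapses to the ynone only on the cold acidic quench, so over-addition is excluded and the hindered, electron-rich methyl benzoate should not compete at −78 °C.

Step 8
Reactants: 14 methyl 2-[13-(benzyloxy)-2-oxotridec-3-yn-1-yl]-4,6-dimethoxybenzoate
Product: 15 methyl 2-[(2S)-13-(benzyloxy)-2-hydroxytridec-3-yn-1-yl]-4,6-dimethoxybenzoate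
Conditions: Ru[(S,S)-TsNCH(Ph)CH(Ph)NH](p-cymene) (1 mol %), i-PrOH, rt
Reagents that add atoms: none
Why: Noyori asymmetric transfer hydrogenation of alkynyl ketones with the (S,S)-TsDPEN ruthenium amido complex delivers hydride to one carbonyl face under base-free conditions, the alkynyl group taking the position that an aryl group takes with aryl ketones, so that the (S)-propargylic alcohol is expected (the enantiomeric catalyst being available should the sense turn out opposite) while the acidic benzylic CH2, the ester and the triple bond are left alone.

Step 9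
Reactants: 15 methyl 2-[(2S)-13-(benzyloxy)-2-hydroxytridec-3-yn-1-yl]-4,6-dimethoxybenzoate
Product: 17 (3R)-3-(11-hydroxyundecyl)-6,8-dimethoxy-3,4-dihydro-1H-isochromen-1-one, via hydroxy ester 16 (not isolated)
Conditions: H2 (1 atm), 10% Pd/C, EtOAc, rt; filter; then p-TsOH·H2O (cat.), toluene, 80 °C
Reagents that add atoms: none
Why: Catalytic hydrogenation over Pd/C saturates the triple bond and hydrogenolyses the benzyl ether without breaking the C3–O bond (the descriptor changes from S to R only because the CIP priorities of the two carbon substituents are exchanged), and acid-catalysed intramolecular transesterification then closes the six-membered lactone through attack of the secondary hydroxyl on the neighbouring ester, with retention at C3.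

Step 10
Reactants: 17 (3R)-3-(11-hydroxyundecyl)-6,8-dimethoxy-3,4-dihydro-1H-isochromen-1-one
Product: 18 (3R)-8-hydroxy-3-(11-hydroxyundecyl)-6-methoxy-3,4-dihydro-1H-isochromen-1-one
Conditions: BCl3 (1 M in CH2Cl2, 3 equiv), CH2Cl2, −78 to 0 °C; then H2O
Reagents that add atoms: none
Why: Chelation-controlled ether cleavage with BCl3, which binds between the lactone carbonyl and the peri C8 methoxy oxygen, should remove only that methyl group as chloromethane and spare the C6 methyl ether, the lactone and the C3 centre, the borate ester of the primary alcohol being hydrolysed on work-up.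

Compound list
1 | 3,5-dimethoxyphenol | COc1cc(O)cc(OC)c1 | starting material
2 | 2-bromo-3,5-dimethoxyphenol | COc1cc(O)c(Br)c(OC)c1 | intermediate
3 | (2-bromo-3,5-dimethoxyphenoxy)trimethylsilane | COc1cc(O[Si](C)(C)C)c(Br)c(OC)c1 | intermediate
4 | lithium 3,5-dimethoxy-2-(trimethylsilyl)phenoxide | [Li+].[O-]c1cc(OC)cc(OC)c1[Si](C)(C)C | intermediate
5 | 3,5-dimethoxy-2-(trimethylsilyl)phenyl trifluoromethanesulfonate | COc1cc(OC)c([Si](C)(C)C)c(OS(=O)(=O)C(F)(F)F)c1 | intermediate
6 | dimethyl malonate | COC(=O)CC(=O)OC | starting material
7 | 3,5-dimethoxybenzyne (1,2-didehydro-3,5-dimethoxybenzene) | COC1=CC(OC)=CC#C1 | intermediate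
8 | potassium 3,5,7-trimethoxy-8-(methoxycarbonyl)bicyclo[4.2.0]octa-1,3,5-trien-7-olate (transient benzocyclobutenoxide, configuration irrelevant) | [K+].[O-]C1(OC)c2c(OC)cc(OC)cc2C1C(=O)OC | intermediate
9 | methyl 2,4-dimethoxy-6-(2-methoxy-2-oxoethyl)benzoate (the dimethyl homophthalate) | COC(=O)Cc1cc(OC)cc(OC)c1C(=O)OC | intermediate
10 | methyl 2,4-dimethoxy-6-{2-[methoxy(methyl)amino]-2-oxoethyl}benzoate | CON(C)C(=O)Cc1cc(OC)cc(OC)c1C(=O)OC | intermediate
11 | undec-10-yn-1-ol | C#CCCCCCCCCCO | starting material
12 | [(undec-10-yn-1-yloxy)methyl]benzene | C#CCCCCCCCCCOCc1ccccc1 | intermediate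
13 | lithium 11-(benzyloxy)undec-1-yn-1-ide | [Li+].[C-]#CCCCCCCCCCOCc1ccccc1 | intermediate
14 | methyl 2-[13-(benzyloxy)-2-oxotridec-3-yn-1-yl]-4,6-dimethoxybenzoate | COC(=O)c1c(OC)cc(OC)cc1CC(=O)C#CCCCCCCCCCOCc1ccccc1 | intermediate
15 | methyl 2-[(2S)-13-(benzyloxy)-2-hydroxytridec-3-yn-1-yl]-4,6-dimethoxybenzoate | COC(=O)c1c(OC)cc(OC)cc1C[C@H](O)C#CCCCCCCCCCOCc1ccccc1 | intermediate
16 | methyl 2-[(2R)-2,13-dihydroxytridecyl]-4,6-dimethoxybenzoate | COC(=O)c1c(OC)cc(OC)cc1C[C@H](O)CCCCCCCCCCCO | intermediate
17 | (3R)-3-(11-hydroxyundecyl)-6,8-dimethoxy-3,4-dihydro-1H-isochromen-1-one | COc1cc(OC)c2c(c1)C[C@@H](CCCCCCCCCCCO)OC2=O | intermediate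
18 | (3R)-8-hydroxy-3-(11-hydroxyundecyl)-6-methoxy-3,4-dihydro-1H-isochromen-1-one | COc1cc(O)c2c(c1)C[C@@H](CCCCCCCCCCCO)OC2=O | target

Total step count: 10 steps.
Longest linear sequence: 9 steps (steps 1 to 5 and 7 to 10, from 3,5-dimethoxyphenol 1); step 6 is a one-step side branch.

Steps most likely to fail

Step 4. The aryl anion may be protonated before it closes onto the ester (plain arylation of the malonate), the product may be arylated a second time, or addition may occur at the wrong aryne carbon. The fallback makes the two bonds one after the other by classical chemistry and sets out from dimethyl malonate 6. Palladium-catalysed alpha-arylation of 6 with commercial 1-bromo-3,5-dimethoxybenzene (COc1cc(Br)cc(OC)c1; Pd(OAc)2, P(t-Bu)3, K3PO4, toluene, 70 °C) should give dimethyl 2-(3,5-dimethoxyphenyl)propanedioate F1. Krapcho dealkoxycarbonylation (LiCl, wet DMSO, 150 °C) should give methyl (3,5-dimethoxyphenyl)acetate F2. Vilsmeier–Haack formylation (POCl3, DMF), ortho to the side chain and para to a methoxy group, should give methyl (2-formyl-3,5-dimethoxyphenyl)acetate F3. Pinnick oxidation (NaClO2, NaH2PO4, 2-methylbut-2-ene, t-BuOH–H2O) should give 2,4-dimethoxy-6-(2-methoxy-2-oxoethyl)benzoic acid F4. O-methylation (MeI, K2CO3, DMF) comes back to the route at 9.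

Step 7. The acetylide may deprotonate the doubly activated benzylic CH2 and so stall the addition, or the tetrahedral alkoxide may attack the neighbouring ester. The fallback forms the same bond under non-basic palladium catalysis and sets out from 9. Selective saponification of the aliphatic ester (LiOH, THF–H2O, 0 °C) should give [3,5-dimethoxy-2-(methoxycarbonyl)phenyl]acetic acid F5. Thioesterification (EtSH, EDC·HCl, DMAP, CH2Cl2) should give methyl 2-[2-(ethylsulfanyl)-2-oxoethyl]-4,6-dimethoxybenzoate F6. Coupling of this thioester with alkyne 12 (PdCl2(dppf), P(2-furyl)3, CuI, Et3N, DMF, 50 °C) comes back to the route at 14.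

Step 8. The ynone may isomerise at its acidic methylene under the catalyst, or the facial selectivity may be poor. The fallback sets the stereocentre on the saturated ketone with an enzyme and sets out from 14. Hydrogenation (H2, 10% Pd/C, EtOAc) saturates the triple bond and removes the benzyl group to give methyl 2-(13-hydroxy-2-oxotridecyl)-4,6-dimethoxybenzoate F7. Reduction with an (R)-selective ketoreductase chosen from a commercial panel (NADP+, i-PrOH as hydride source, phosphate buffer pH 7, DMSO cosolvent, 30 °C) comes back to the route at 16.

Further compounds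
F1 | step 4 | dimethyl 2-(3,5-dimethoxyphenyl)propanedioate | COC(=O)C(C(=O)OC)c1cc(OC)cc(OC)c1
F2 | step 4 | methyl (3,5-dimethoxyphenyl)acetate | COC(=O)Cc1cc(OC)cc(OC)c1
F3 | step 4 | methyl (2-formyl-3,5-dimethoxyphenyl)acetate | COC(=O)Cc1cc(OC)cc(OC)c1C=O
F4 | step 4 | 2,4-dimethoxy-6-(2-methoxy-2-oxoethyl)benzoic acid | COC(=O)Cc1cc(OC)cc(OC)c1C(=O)O
F5 | step 7 | [3,5-dimethoxy-2-(methoxycarbonyl)phenyl]acetic acid | COC(=O)c1c(OC)cc(OC)cc1CC(=O)O
F6 | step 7 | methyl 2-[2-(ethylsulfanyl)-2-oxoethyl]-4,6-dimethoxybenzoate | CCSC(=O)Cc1cc(OC)cc(OC)c1C(=O)OC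
F7 | step 8 | methyl 2-(13-hydroxy-2-oxotridecyl)-4,6-dimethoxybenzoate | COC(=O)c1c(OC)cc(OC)cc1CC(=O)CCCCCCCCCCCO
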